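**Retrosynthetic overview**

1. The strategy rests on ring C: its O1–C2 bond is the ester bond between the C8a phenol oxygen of ring A and the carboxyl carbon of the 3,4-dioxygenated benzoic acid (ring B), and C3 is the α-carbon of the C4 aryl ketone. C2=C3 is therefore cut back to an aryl ester and a keto ylide on C3.
2. Ester ylide 15 comes from hydroxy phosphorane 12 and acid chloride 14; 12 comes from methyl salicylate 9 and methylenetriphenylphosphorane.
3. Ring A (O5 benzyl, O7 methyl, O8 MOM, O8a free) is drawn from 5-hydroxyvanillin: bis-MOM ether, Baeyer–Villiger oxidation to the C5 oxygen, benzylation, MOM-directed ortho-lithiation/carboxylation for C4, then O8 and O8a are told apart through the ester.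
4. After ring closure: MOM-to-acetate exchange at O8, C3 hydroxylation through the DMDO epoxide, hydrogenolysis.
5. Ring order: rings A and B are bought, ring C is the only ring made (step 10).

Key step: step 10

Remark on the chemistry: intermediates 16 and 20 are racemic and transient (one enantiomer is drawn). Their stereocentres are erased in the step that forms them, and the target is achiral.

**Route**

Step 1
Reactants: 1 3,4-dihydroxy-5-methoxybenzaldehyde (5-hydroxyvanillin)
Product: 2 3-methoxy-4,5-bis(methoxymethoxy)benzaldehyde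
Conditions: MOMCl (2.6 equiv), i-Pr2NEt, CH2Cl2, 0 °C to rt
Reagents that add atoms: chloromethyl methyl ether, COCCl
Why: Double O-alkylation of the catechol by the reactive α-chloro ether (MOM ether formation), with no selectivity between the two phenols required.

Step 2
Reactants: 2 3-methoxy-4,5-bis(methoxymethoxy)benzaldehyde
Product: 4 3-methoxy-4,5-bis(methoxymethoxy)phenol, via aryl formate 3 (not isolated)
Conditions: mCPBA, CH2Cl2, rt; then K2CO3 (cat.), MeOH, rt, under N2
Reagents that add atoms: 3-chloroperoxybenzoic acid, O=C(OO)c1cccc(Cl)c1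
Why: Baeyer–Villiger oxidation in which the electron-rich trialkoxyaryl group migrates in preference to hydride to give formate 3, which mild methanolysis cleaves to the phenol that becomes O5.

Step 3
Reactants: 4 3-methoxy-4,5-bis(methoxymethoxy)phenol
Product: 5 5-(benzyloxy)-1-methoxy-2,3-bis(methoxymethoxy)benzene
Conditions: BnBr, K2CO3, DMF, rt
Reagents that add atoms: benzyl bromide, BrCc1ccccc1
Why: Williamson ether synthesis on the only free phenol.

Step 4
Reactants: 5 5-(benzyloxy)-1-methoxy-2,3-bis(methoxymethoxy)benzene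
Product: 7 methyl 6-(benzyloxy)-4-methoxy-2,3-bis(methoxymethoxy)benzoate, via aryllithium 6 (not isolated)
Conditions: n-BuLi (1.2 equiv), THF, 0 °C, 1 h; then inverse addition to ClCO2Me (3 equiv), THF, −78 °C
Reagents that add atoms: methyl chloroformate, COC(=O)Cl
Why: Directed ortho-metalation at the only ring CH that is ortho to a MOM ether (flanked by OMOM and OBn; the other CH lies between the weaker directors OBn and OMe), followed by acylation of the aryllithium with a chloroformate, with inverse addition suppressing ketone formation.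

Step 5
Reactants: 7 methyl 6-(benzyloxy)-4-methoxy-2,3-bis(methoxymethoxy)benzoate
Product: 8 methyl 6-(benzyloxy)-2,3-dihydroxy-4-methoxybenzoate
Conditions: HCl (cat., conc.), MeOH, 45 °C, under N2
Reagents that add atoms: none
Why: Acid-catalysed acetal methanolysis should remove both MOM groups while the benzyl ether, the methyl ether and the methyl ester (in methanol) are untouched.

Step 6
Reactants: 8 methyl 6-(benzyloxy)-2,3-dihydroxy-4-methoxybenzoate
Product: 9 methyl 6-(benzyloxy)-2-hydroxy-4-methoxy-3-(methoxymethoxy)benzoate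
Conditions: NaH (2.1 equiv), DMF, 0 °C; then MOMCl (1.0 equiv), −20 to 0 °C; H2O
Reagents that add atoms: chloromethyl methyl ether, COCCl
Why: Regioselective Williamson mono-alkylation of the catechol dianion, in which the oxide ortho to the ester is conjugated with and chelated to the carbonyl, so the more basic 3-oxide should take the single equivalent of MOMCl; any bis-ether formed is compound 7 and returns through step 5.

Step 7
Reactants: 9 methyl 6-(benzyloxy)-2-hydroxy-4-methoxy-3-(methoxymethoxy)benzoate; 10 methyltriphenylphosphonium bromide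
Product: 12 1-[6-(benzyloxy)-2-hydroxy-4-methoxy-3-(methoxymethoxy)phenyl]-2-(triphenylphosphoranylidene)ethan-1-one, via methylenetriphenylphosphorane 11 (not isolated)
Conditions: 10 (3.3 equiv), n-BuLi (3.2 equiv), THF, 0 °C; then 9, 0 °C to reflux; H2O
Reagents that add atoms: none
Why: Acylation of a non-stabilised ylide by an ester with transylidation (Bestmann-type): one equivalent of 11 deprotonates the phenol, a second adds to the ester with loss of methoxide, and a third deprotonates the β-ketophosphonium ion to the stabilised ylide.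

Step 8
Reactants: 13 3,4-bis(benzyloxy)benzoic acid
Product: 14 3,4-bis(benzyloxy)benzoyl chloride
Conditions: (COCl)2, DMF (cat.), CH2Cl2, 0 °C to rt
Reagents that add atoms: oxalyl chloride, O=C(Cl)C(=O)Cl
Why: Acid chloride formation through the catalytic Vilsmeier-type chloroiminium species, which benzyl ethers tolerate.

Step 9
Reactants: 12 1-[6-(benzyloxy)-2-hydroxy-4-methoxy-3-(methoxymethoxy)phenyl]-2-(triphenylphosphoranylidene)ethan-1-one; 14 3,4-bis(benzyloxy)benzoyl chloride
Product: 15 3-(benzyloxy)-5-methoxy-6-(methoxymethoxy)-2-[(triphenylphosphoranylidene)acetyl]phenyl 3,4-bis(benzyloxy)benzoate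
Conditions: Et3N (1.2 equiv), DMAP (cat.), CH2Cl2, 0 °C to rt; used crude
Reagents that add atoms: none
Why: DMAP-catalysed O-acylation of the phenol, since the keto-stabilised ylide carbon is a poor acyl acceptor and any acyl group that lands on the ylide oxygen should be passed on to the phenoxide.

Step 10
Reactants: 15 3-(benzyloxy)-5-methoxy-6-(methoxymethoxy)-2-[(triphenylphosphoranylidene)acetyl]phenyl 3,4-bis(benzyloxy)benzoate
Product: 17 5-(benzyloxy)-2-[3,4-bis(benzyloxy)phenyl]-7-methoxy-8-(methoxymethoxy)-4H-chromen-4-one, via oxaphosphetane 16 (not isolated)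
Conditions: PhMe, reflux, Ar
Reagents that add atoms: none
Why: Intramolecular Wittig olefination of an ester carbonyl by a keto-stabilised ylide, the reaction type known for o-acyloxyphenacylidene triphenylphosphoranes giving chromones and flavones: the ylide carbon (future C3) adds to the carbonyl carbon of the aryl benzoate (future C2) in a 6-exo-trig closure that completes ring C (O1–C2–C3–C4–C4a–C8a) as oxaphosphetane 16, which undergoes cycloreversion to C2=C3 and Ph3P=O. No stereocentre remains, because the two transient centres of 16 are erased in the elimination. The step needs chemoselectivity for olefination over O-to-C acyl transfer (expulsion of the C8a aryloxide from the tetrahedral adduct); under neutral, aprotic, base-free conditions that aryloxide stays tethered and can only re-add, whereas loss of Ph3P=O is irreversible, so the adduct should be funnelled to the flavone. The two ortho oxygens at C5 and C8a twist the C4 carbonyl out of the ring plane, which lowers the stabilisation of the ylide and raises its nucleophilicity, and the benzoate is the only carbonyl within its reach.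

Step 11
Reactants: 17 5-(benzyloxy)-2-[3,4-bis(benzyloxy)phenyl]-7-methoxy-8-(methoxymethoxy)-4H-chromen-4-one
Product: 18 5-(benzyloxy)-2-[3,4-bis(benzyloxy)phenyl]-8-hydroxy-7-methoxy-4H-chromen-4-one
Conditions: HCl (cat.), MeOH–CH2Cl2, rt to 40 °C
Reagents that add atoms: none
Why: Acid-catalysed MOM acetal cleavage under methanolic HCl, to which the benzyl ethers and the flavone core are stable.

Step 12
Reactants: 18 5-(benzyloxy)-2-[3,4-bis(benzyloxy)phenyl]-8-hydroxy-7-methoxy-4H-chromen-4-one
Product: 19 5-(benzyloxy)-2-[3,4-bis(benzyloxy)phenyl]-7-methoxy-4-oxo-4H-chromen-8-yl acetate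
Conditions: Ac2O, pyridine, DMAP (cat.), CH2Cl2, 0 °C to rt
Reagents that add atoms: acetic anhydride, CC(=O)OC(C)=O
Why: DMAP-catalysed acetylation of the only free hydroxyl group in the molecule.

Step 13
Reactants: 19 5-(benzyloxy)-2-[3,4-bis(benzyloxy)phenyl]-7-methoxy-4-oxo-4H-chromen-8-yl acetate
Product: 21 5-(benzyloxy)-2-[3,4-bis(benzyloxy)phenyl]-3-hydroxy-7-methoxy-4-oxo-4H-chromen-8-yl acetate, via flavone epoxide 20 (not isolated)
Conditions: DMDO (acetone solution, excess), CH2Cl2, 0 °C to rt; then TsOH·H2O (cat.), CH2Cl2, rt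
Reagents that add atoms: dimethyldioxirane, CC1(C)OO1
Why: Dioxirane epoxidation of the flavone C2=C3 bond followed by acid-catalysed opening of the 2,3-epoxide through the C2 cation (stabilised by O1 and the aryl group) and loss of H3 to the 3-hydroxyflavone; no MOM group is left to suffer from the acid and the aryl acetate tolerates both reagents.

Step 14
Reactants: 21 5-(benzyloxy)-2-[3,4-bis(benzyloxy)phenyl]-3-hydroxy-7-methoxy-4-oxo-4H-chromen-8-yl acetate
Product: 22 2-(3,4-dihydroxyphenyl)-3,5-dihydroxy-7-methoxy-4-oxo-4H-chromen-8-yl acetate (gossypetin 7-methyl ether 8-acetate)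
Conditions: H2 (1 atm), Pd/C (10 wt% Pd), EtOAc–THF, rt
Reagents that add atoms: none
Why: Hydrogenolysis of the three benzyl ethers under neutral conditions in an aprotic solvent, which should leave the aryl acetate and the flavonol double bond intact.

**Compound list**

1 | 3,4-dihydroxy-5-methoxybenzaldehyde (5-hydroxyvanillin) | COc1cc(C=O)cc(O)c1O | starting material
2 | 3-methoxy-4,5-bis(methoxymethoxy)benzaldehyde | COCOc1cc(C=O)cc(OC)c1OCOC | intermediate
3 | 3-methoxy-4,5-bis(methoxymethoxy)phenyl formate (not isolated) | O=COc1cc(OC)c(OCOC)c(OCOC)c1 | intermediate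
4 | 3-methoxy-4,5-bis(methoxymethoxy)phenol | Oc1cc(OC)c(OCOC)c(OCOC)c1 | intermediate
5 | 5-(benzyloxy)-1-methoxy-2,3-bis(methoxymethoxy)benzene | COCOc1cc(OCc2ccccc2)cc(OC)c1OCOC | intermediate
6 | [6-(benzyloxy)-4-methoxy-2,3-bis(methoxymethoxy)phenyl]lithium (not isolated) | [Li]c1c(OCc2ccccc2)cc(OC)c(OCOC)c1OCOC | intermediate
7 | methyl 6-(benzyloxy)-4-methoxy-2,3-bis(methoxymethoxy)benzoate | COC(=O)c1c(OCc2ccccc2)cc(OC)c(OCOC)c1OCOC | intermediate
8 | methyl 6-(benzyloxy)-2,3-dihydroxy-4-methoxybenzoate | COC(=O)c1c(OCc2ccccc2)cc(OC)c(O)c1O | intermediate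
9 | methyl 6-(benzyloxy)-2-hydroxy-4-methoxy-3-(methoxymethoxy)benzoate | COC(=O)c1c(OCc2ccccc2)cc(OC)c(OCOC)c1O | intermediate
10 | methyltriphenylphosphonium bromide | C[P+](c1ccccc1)(c1ccccc1)c1ccccc1.[Br-] | starting material
11 | methylenetriphenylphosphorane (not isolated) | C=P(c1ccccc1)(c1ccccc1)c1ccccc1 | intermediate
12 | 1-[6-(benzyloxy)-2-hydroxy-4-methoxy-3-(methoxymethoxy)phenyl]-2-(triphenylphosphoranylidene)ethan-1-one | O=C(C=P(c1ccccc1)(c1ccccc1)c1ccccc1)c1c(OCc2ccccc2)cc(OC)c(OCOC)c1O | intermediate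
13 | 3,4-bis(benzyloxy)benzoic acid | OC(=O)c1ccc(OCc2ccccc2)c(OCc2ccccc2)c1 | starting material
14 | 3,4-bis(benzyloxy)benzoyl chloride | O=C(Cl)c1ccc(OCc2ccccc2)c(OCc2ccccc2)c1 | intermediate
15 | 3-(benzyloxy)-5-methoxy-6-(methoxymethoxy)-2-[(triphenylphosphoranylidene)acetyl]phenyl 3,4-bis(benzyloxy)benzoate | O=C(C=P(c1ccccc1)(c1ccccc1)c1ccccc1)c1c(OCc2ccccc2)cc(OC)c(OCOC)c1OC(=O)c1ccc(OCc2ccccc2)c(OCc2ccccc2)c1 | intermediate
16 | cis-fused 2,2,2-triphenyl-1,2-oxaphosphetane across C2–C3 of the chroman-4-one (P on C3, O on C2; racemic, one enantiomer drawn; not isolated) | O=C1c2c(OCc3ccccc3)cc(OC)c(OCOC)c2O[C@]2(c3ccc(OCc4ccccc4)c(OCc4ccccc4)c3)OP(c3ccccc3)(c3ccccc3)(c3ccccc3)[C@H]12 | intermediate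
17 | 5-(benzyloxy)-2-[3,4-bis(benzyloxy)phenyl]-7-methoxy-8-(methoxymethoxy)-4H-chromen-4-one | COCOc1c(OC)cc(OCc2ccccc2)c2c(=O)cc(-c3ccc(OCc4ccccc4)c(OCc4ccccc4)c3)oc12 | intermediate
18 | 5-(benzyloxy)-2-[3,4-bis(benzyloxy)phenyl]-8-hydroxy-7-methoxy-4H-chromen-4-one | COc1cc(OCc2ccccc2)c2c(=O)cc(-c3ccc(OCc4ccccc4)c(OCc4ccccc4)c3)oc2c1O | intermediate
19 | 5-(benzyloxy)-2-[3,4-bis(benzyloxy)phenyl]-7-methoxy-4-oxo-4H-chromen-8-yl acetate | COc1cc(OCc2ccccc2)c2c(=O)cc(-c3ccc(OCc4ccccc4)c(OCc4ccccc4)c3)oc2c1OC(C)=O | intermediate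
20 | 5-(benzyloxy)-2-[3,4-bis(benzyloxy)phenyl]-2,3-epoxy-7-methoxy-4-oxochroman-8-yl acetate (racemic, one enantiomer drawn; not isolated) | COc1cc(OCc2ccccc2)c2c(c1OC(C)=O)O[C@]1(c3ccc(OCc4ccccc4)c(OCc4ccccc4)c3)O[C@@H]1C2=O | intermediate
21 | 5-(benzyloxy)-2-[3,4-bis(benzyloxy)phenyl]-3-hydroxy-7-methoxy-4-oxo-4H-chromen-8-yl acetate | COc1cc(OCc2ccccc2)c2c(=O)c(O)c(-c3ccc(OCc4ccccc4)c(OCc4ccccc4)c3)oc2c1OC(C)=O | intermediate
22 | 2-(3,4-dihydroxyphenyl)-3,5-dihydroxy-7-methoxy-4-oxo-4H-chromen-8-yl acetate (gossypetin 7-methyl ether 8-acetate) | COc1cc(O)c2c(=O)c(O)c(-c3ccc(O)c(O)c3)oc2c1OC(C)=O | target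

**Step count**

Total steps: 14. Longest linear sequence: 13 (steps 1–7 and 9–14, from 5-hydroxyvanillin); step 8 is the one-step side branch.

**Steps most likely to fail**

1. Step 10. The ylide may add only sluggishly to the hindered, electron-rich benzoate, and on prolonged heating the tetrahedral adduct may be diverted into acyl transfer or the ester may be cleaved by adventitious water. The fallback is the Baker–Venkataraman sequence; it sets out from 12 and comes back at 18.
 - Phosphorane 12 is cleaved hydrolytically (aq. NaOH, EtOH, reflux) to the methyl ketone 1-[6-(benzyloxy)-2-hydroxy-4-methoxy-3-(methoxymethoxy)phenyl]ethan-1-one F1.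
 - F1 is acylated with 14 (pyridine, DMAP) to 2-acetyl-3-(benzyloxy)-5-methoxy-6-(methoxymethoxy)phenyl 3,4-bis(benzyloxy)benzoate F2.
 - KOH in pyridine at 50 °C moves the aroyl group from oxygen to the enolate carbon and should give 1-[6-(benzyloxy)-2-hydroxy-4-methoxy-3-(methoxymethoxy)phenyl]-3-[3,4-bis(benzyloxy)phenyl]propane-1,3-dione F3.
 - HCl in MeOH–THF at 50 °C should cyclodehydrate F3 and remove the MOM group in the same operation, delivering 18.

2. Step 7. The phenoxide formed first, together with the two ortho substituents, may deactivate the ester so far that addition of the ylide stalls. The fallback masks the phenol so that a neutral silylated salicylate reacts instead of a phenoxide ester; it sets out from 9 and comes back at 12.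
 - 9 is silylated (TBSOTf, 2,6-lutidine, CH2Cl2) to methyl 6-(benzyloxy)-2-[(tert-butyldimethylsilyl)oxy]-4-methoxy-3-(methoxymethoxy)benzoate F4.
 - F4 is treated with methylenetriphenylphosphorane (2.2 equiv, THF, reflux) to give 1-{6-(benzyloxy)-2-[(tert-butyldimethylsilyl)oxy]-4-methoxy-3-(methoxymethoxy)phenyl}-2-(triphenylphosphoranylidene)ethan-1-one F5.
 - TBAF buffered with AcOH in THF removes the silyl group to give 12.

3. Step 4. Lithiation may occur in part at the ring position between OBn and OMe, or at the benzylic CH2 with subsequent [1,2]-Wittig rearrangement. The fallback replaces metalation by phenol-directed ortho-formylation; it sets out from 1, comes back at 9, and bypasses steps 4–6.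
 - The 4-OH of 1, which is para to the formyl group and the more acidic, is alkylated selectively (MOMCl 1.0 equiv, K2CO3 1.0 equiv, acetone, 0 °C) to 3-hydroxy-5-methoxy-4-(methoxymethoxy)benzaldehyde F6.
 - PivCl, Et3N and DMAP give 5-formyl-3-methoxy-2-(methoxymethoxy)phenyl pivalate F7.
 - mCPBA gives 5-(formyloxy)-3-methoxy-2-(methoxymethoxy)phenyl pivalate F8, and brief methanolysis (K2CO3 cat., MeOH) gives 5-hydroxy-3-methoxy-2-(methoxymethoxy)phenyl pivalate F9.
 - BnBr and K2CO3 in DMF give 5-(benzyloxy)-3-methoxy-2-(methoxymethoxy)phenyl pivalate F10.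
 - NaOMe in MeOH at 50 °C frees 5-(benzyloxy)-3-methoxy-2-(methoxymethoxy)phenol F11.
 - Magnesium-mediated ortho-formylation (MgCl2, Et3N, paraformaldehyde, MeCN, reflux) can only reach the single free ortho position and should give 6-(benzyloxy)-2-hydroxy-4-methoxy-3-(methoxymethoxy)benzaldehyde F12.
 - Pinnick oxidation (NaClO2, NaH2PO4, 2-methyl-2-butene, t-BuOH–H2O) gives 6-(benzyloxy)-2-hydroxy-4-methoxy-3-(methoxymethoxy)benzoic acid F13.
 - TMSCHN2 in MeOH–PhMe gives 9.

**Further compounds**

F1 | step 10 | 1-[6-(benzyloxy)-2-hydroxy-4-methoxy-3-(methoxymethoxy)phenyl]ethan-1-one | CC(=O)c1c(OCc2ccccc2)cc(OC)c(OCOC)c1O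
F2 | step 10 | 2-acetyl-3-(benzyloxy)-5-methoxy-6-(methoxymethoxy)phenyl 3,4-bis(benzyloxy)benzoate | CC(=O)c1c(OCc2ccccc2)cc(OC)c(OCOC)c1OC(=O)c1ccc(OCc2ccccc2)c(OCc2ccccc2)c1
F3 | step 10 | 1-[6-(benzyloxy)-2-hydroxy-4-methoxy-3-(methoxymethoxy)phenyl]-3-[3,4-bis(benzyloxy)phenyl]propane-1,3-dione | O=C(CC(=O)c1ccc(OCc2ccccc2)c(OCc2ccccc2)c1)c1c(OCc2ccccc2)cc(OC)c(OCOC)c1O
F4 | step 7 | methyl 6-(benzyloxy)-2-[(tert-butyldimethylsilyl)oxy]-4-methoxy-3-(methoxymethoxy)benzoate | COC(=O)c1c(OCc2ccccc2)cc(OC)c(OCOC)c1O[Si](C)(C)C(C)(C)C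
F5 | step 7 | 1-{6-(benzyloxy)-2-[(tert-butyldimethylsilyl)oxy]-4-methoxy-3-(methoxymethoxy)phenyl}-2-(triphenylphosphoranylidene)ethan-1-one | O=C(C=P(c1ccccc1)(c1ccccc1)c1ccccc1)c1c(OCc2ccccc2)cc(OC)c(OCOC)c1O[Si](C)(C)C(C)(C)C
F6 | step 4 | 3-hydroxy-5-methoxy-4-(methoxymethoxy)benzaldehyde | COCOc1c(O)cc(C=O)cc1OC
F7 | step 4 | 5-formyl-3-methoxy-2-(methoxymethoxy)phenyl pivalate | COCOc1c(OC(=O)C(C)(C)C)cc(C=O)cc1OC
F8 | step 4 | 5-(formyloxy)-3-methoxy-2-(methoxymethoxy)phenyl pivalate | COCOc1c(OC(=O)C(C)(C)C)cc(OC=O)cc1OC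
F9 | step 4 | 5-hydroxy-3-methoxy-2-(methoxymethoxy)phenyl pivalate | COCOc1c(OC(=O)C(C)(C)C)cc(O)cc1OC
F10 | step 4 | 5-(benzyloxy)-3-methoxy-2-(methoxymethoxy)phenyl pivalate | COCOc1c(OC(=O)C(C)(C)C)cc(OCc2ccccc2)cc1OC
F11 | step 4 | 5-(benzyloxy)-3-methoxy-2-(methoxymethoxy)phenol | COCOc1c(O)cc(OCc2ccccc2)cc1OC
F12 | step 4 | 6-(benzyloxy)-2-hydroxy-4-methoxy-3-(methoxymethoxy)benzaldehyde | O=Cc1c(OCc2ccccc2)cc(OC)c(OCOC)c1O
F13 | step 4 | 6-(benzyloxy)-2-hydroxy-4-methoxy-3-(methoxymethoxy)benzoic acid | OC(=O)c1c(OCc2ccccc2)cc(OC)c(OCOC)c1O
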